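- Once the reagent has reacted, target and isomer of the product should together hold what the reagent charge can make, at whatever later hour. In larch and alder I therefore reckon with a pool of 95.0% of the starting material charged. Reagent is the limiting reagent, and the earliest readings, 91% in alpha and 90% in beta, already stand close to that pool.

all flasks: initiator 0.5 mol%

| flask | starting material | reagent | remark | time |
|---|---|---|---|---|
| alpha | 0.40 M | 0.95 equiv | run made earlier |  |
| beta | 0.60 M | 0.95 equiv | run made earlier |  |
| larch | 0.80 M | 0.950 equiv |  | 30 min |
| alder | 0.80 M | 0.950 equiv |  | 80 min |

| run | time / min | target / % |
|---|---|---|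
| alpha | 1.00 | 91 |
| alpha | 3.00 | 84 |
| alpha | 5.00 | 86 |
| alpha | 8.00 | 75 |
| alpha | 10.0 | 74 |
| alpha | 15.0 | 64 |
| alpha | 20.0 | 60 |
| beta | 1.33 | 90 |
| beta | 2.00 | 88 |
| beta | 3.00 | 87 |
| beta | 5.00 | 80 |
| beta | 8.00 | 77 |
| beta | 12.0 | 69 |
| beta | 20.0 | 61 |

(readings scatter by 2 percentage points)

- which of the two there is more of at the end, larch (target / isomer of the product)
- which of the two there is more of at the end, alder (target / isomer of the product)
- amount of target at the end, in percent of the starting material charged, larch
- amount of target at the end, in percent of the starting material charged, alder

- the numbers in the tables scatter by 2 percentage points (one standard deviation)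

- I follow the fraction left, not the fraction made. In alpha, the share of the pool still target is 77.9% at 10.0 min and 63.2% at 20.0 min. Beta reads 61% at 20.0 min against 60% for alpha, so I carry these shares to 0.80 M.
- The share drops 22.1% in the first 10.0 min but 14.7% in the next, less, so I expect it to level off. The floor share, the part of the pool that stays target once the fall has stopped, comes from assuming that each equal stretch of time keeps the same fraction of the share above the floor. That gives 33.7%, with 66.7% kept per 10.0 min. It rests on two readings, each scattered by 2 percentage points, so I hold it loosely.
- When you come, I expect larch at 30 min to hold 50.7% target and 44.3% isomer, so more target. I expect alder at 80 min to hold 34.5% target and 60.5% isomer, so more isomer. Add no reagent: these figures are shares of the pool as charged.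
- The forecast also puts target ahead in larch and isomer of the product ahead in alder, but with 49% and 20% of target, the second below my figure, taking a loss that “looks first order”.
- The flasks give 50.0% target against 45.0% isomer in larch, and 36.6% target against 58.4% isomer in alder.

    starting material + second chain carrier → released group + first chain carrier (k = 1.80 × 10⁵ /M/s)
    2 first chain carrier → ended chains (k = 7.60 × 10⁸ /M/s)
    initiator → 2 initiating radical (k = 5.40 × 10⁻⁵ /s)
    target ⇌ isomer of the product (K = 1.70, k = 4.90 × 10⁻⁴ /s)
    reagent + first chain carrier → target + second chain carrier (k = 6.90 × 10⁶ /M/s)
    starting material + initiating radical → capped initiator + first chain carrier (k = 8.00 × 10⁶ /M/s)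

- The neighbouring flask is larch with 0.570 equiv of reagent, so its pool is 57.0%. The same floor share and the same kept fraction, applied to this smaller pool, give 30.4% target at 30 min. The flask gives 30.0% target and 27.0% isomer, with 0% of its reagent left, and starting material, the largest part, stands at 42.9%.

The numbers in the tables were generated by integration on assumed constants.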